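## Retrosynthetic overview

1. Feature (germacrane locants): the α-methylene-γ-butyrolactone O–C8–C7–C11(=C13H2)–C12(=O) is the sum of an aldehyde (C8), the inner π-bond of a terminal allene (C7=C11, C13 outside) and CO (C12). Its C7–C8 bond is also a bond of the ten-membered carbocycle C1–C10.
2. Target 25 ⇐ bis-silyl ether 24 ⇐ acyclic allenyl aldehyde 23 + CO. One metal-mediated step forms C7–C8 (ten-membered ring first, in the oxametallacycle), then C11–C12 and C12–O (γ-lactone second).
3. 23 ⇐ Z-enal 16: C6–C7 by reagent-controlled allenylation, then acylation with (R)-2-methylbutanoic acid; the C8 aldehyde is unveiled last from a primary silyl ether.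
4. 16 ⇐ alkyne 11 ⇐ Z-enal 7: each Z-trisubstituted alkene by syn-addition of a methylcuprate to an ynoate; C2 by catalytic asymmetric propargylation of 7.
5. C9 comes from (S)-glyceraldehyde acetonide 1.

Key step: step 17

Remark: locants C1–C13 are germacrane locants (lactone oxygen on C8, ester on C6, hydroxyls on C2 and C9, methyls on C4 and C10). Abbreviations: TBS = tert-butyldimethylsilyl; TEMPO = 2,2,6,6-tetramethylpiperidin-1-oxyl; TRIP acid = 3,3'-bis(2,4,6-triisopropylphenyl)-1,1'-binaphthalene-2,2'-diyl hydrogen phosphate; PPTS = pyridinium 4-toluenesulfonate; DMAP = 4-(dimethylamino)pyridine; DCC = N,N'-dicyclohexylcarbodiimide; DMP = Dess–Martin periodinane.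

Assumption: the enantiomers named for the two chiral controllers (TRIP acid in step 6, diazaborolidine in step 13) are those expected to deliver the nucleophile to the Si face of the aldehyde; both antipodes are available, and the sense is to be confirmed by Mosher ester analysis on first use.

## Route

Step 1
Reactants: 1 (4S)-2,2-dimethyl-1,3-dioxolane-4-carbaldehyde
Product: 2 (4R)-4-(2,2-dibromoethenyl)-2,2-dimethyl-1,3-dioxolane
Conditions: CBr4, PPh3, Et3N, CH2Cl2, 0 °C
Reagents that add atoms: carbon tetrabromide, BrC(Br)(Br)Br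
Why: First stage of the Corey–Fuchs sequence (dibromo-olefination of an aldehyde by Ph3P=CBr2); no new stereocentre, and the α-oxygenated centre is kept by the low temperature and the amine buffer.

Step 2
Reactants: 2 (4R)-4-(2,2-dibromoethenyl)-2,2-dimethyl-1,3-dioxolane
Product: 4 methyl 3-[(4R)-2,2-dimethyl-1,3-dioxolan-4-yl]prop-2-ynoate, via lithium acetylide 3 (not isolated)
Conditions: n-BuLi (2.1 equiv), THF, −78 °C; then ClCO2Me, −78 to 0 °C
Reagents that add atoms: methyl chloroformate, COC(=O)Cl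
Why: Second stage of the Corey–Fuchs sequence: elimination and lithium–bromine exchange give acetylide 3, which is C-acylated by the chloroformate; no stereocentre is touched.

Step 3
Reactants: 4 methyl 3-[(4R)-2,2-dimethyl-1,3-dioxolan-4-yl]prop-2-ynoate
Product: 5 methyl (2Z)-3-[(4R)-2,2-dimethyl-1,3-dioxolan-4-yl]but-2-enoate
Conditions: Me2CuLi (from MeLi, CuI), THF, −78 °C; NH4Cl/MeOH quench at −78 °C
Reagents that add atoms: lithium dimethylcuprate, [Li+].C[Cu-]C
Why: Conjugate syn-carbocupration of the ynoate by the Gilman reagent and protonation of the alkenyl copper with retention at −78 °C should put the dioxolanyl carbon cis to the ester, which is the Z geometry of C1=C10.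

Step 4
Reactants: 5 methyl (2Z)-3-[(4R)-2,2-dimethyl-1,3-dioxolan-4-yl]but-2-enoate
Product: 6 (2Z)-3-[(4R)-2,2-dimethyl-1,3-dioxolan-4-yl]but-2-en-1-ol
Conditions: i-Bu2AlH (2.2 equiv), CH2Cl2, −78 °C; Rochelle salt work-up
Reagents that add atoms: none
Why: 1,2-Reduction of the enoate by two hydrides of i-Bu2AlH should give the allylic alcohol with the alkene geometry unchanged.

Step 5
Reactants: 6 (2Z)-3-[(4R)-2,2-dimethyl-1,3-dioxolan-4-yl]but-2-en-1-ol
Product: 7 (2Z)-3-[(4R)-2,2-dimethyl-1,3-dioxolan-4-yl]but-2-enal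
Conditions: TEMPO (10 mol%), PhI(OAc)2, CH2Cl2, rt
Reagents that add atoms: none
Why: Oxoammonium oxidation of a primary allylic alcohol, a non-basic method known to deliver Z-enals without Z to E isomerisation.

Step 6
Reactants: 7 (2Z)-3-[(4R)-2,2-dimethyl-1,3-dioxolan-4-yl]but-2-enal; 8 allenylboronic acid pinacol ester
Product: 9 (4S,5Z)-6-[(4R)-2,2-dimethyl-1,3-dioxolan-4-yl]hept-5-en-1-yn-4-ol
Conditions: (S)-TRIP acid (10 mol%), 4 Å molecular sieves, toluene, −20 °C to rt; aq. NaHCO3 work-up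
Reagents that add atoms: none
Why: Chiral phosphoric acid-catalysed allenylboration (SE2' propargylation) through a closed six-membered transition state; the (S)-catalyst is expected to direct attack to the Si face of the aldehyde and so to set C2 as S under catalyst control.

Step 7
Reactants: 9 (4S,5Z)-6-[(4R)-2,2-dimethyl-1,3-dioxolan-4-yl]hept-5-en-1-yn-4-ol
Product: 10 (2R,3Z,5S)-3-methyloct-3-en-7-yne-1,2,5-triol
Conditions: PPTS (20 mol%), MeOH, 40 °C
Reagents that add atoms: none
Why: Acid-catalysed transacetalisation to methanol removes the terminal acetonide, and pyridinium tosylate is too weak an acid to ionise the two allylic alcohols.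

Step 8
Reactants: 10 (2R,3Z,5S)-3-methyloct-3-en-7-yne-1,2,5-triol
Product: 11 (4S,5Z,7R)-4,7,8-tris(tert-butyldimethylsilyloxy)-6-methyloct-5-en-1-yne
Conditions: TBSOTf (3.6 equiv), 2,6-lutidine, CH2Cl2, −78 to 0 °C
Reagents that add atoms: tert-butyldimethylsilyl trifluoromethanesulfonate, CC(C)(C)[Si](C)(C)OS(=O)(=O)C(F)(F)F
Why: Silylation with the silyl triflate and a hindered pyridine base should protect the primary and both secondary hydroxyls without touching the alkyne C–H.

Step 9
Reactants: 11 (4S,5Z,7R)-4,7,8-tris(tert-butyldimethylsilyloxy)-6-methyloct-5-en-1-yne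
Product: 13 methyl (5S,6Z,8R)-5,8,9-tris(tert-butyldimethylsilyloxy)-7-methylnon-6-en-2-ynoate, via lithium acetylide 12 (not isolated)
Conditions: n-BuLi (1.1 equiv), THF, −78 °C; then ClCO2Me, −78 to −20 °C
Reagents that add atoms: methyl chloroformate, COC(=O)Cl
Why: Deprotonation of the terminal alkyne and C-acylation of the lithium acetylide by a chloroformate (alkyne carboxylation); no stereocentre is involved.

Step 10
Reactants: 13 methyl (5S,6Z,8R)-5,8,9-tris(tert-butyldimethylsilyloxy)-7-methylnon-6-en-2-ynoate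
Product: 14 methyl (2Z,5S,6Z,8R)-5,8,9-tris(tert-butyldimethylsilyloxy)-3,7-dimethylnona-2,6-dienoate
Conditions: Me2CuLi (from MeLi, CuI), THF, −78 °C; NH4Cl/MeOH quench at −78 °C
Reagents that add atoms: lithium dimethylcuprate, [Li+].C[Cu-]C
Why: The same syn-carbocupration and cold protonation as in step 3 should place C3 cis to the ester and so fix the Z geometry of C4=C5.

Step 11
Reactants: 14 methyl (2Z,5S,6Z,8R)-5,8,9-tris(tert-butyldimethylsilyloxy)-3,7-dimethylnona-2,6-dienoate
Product: 15 (2Z,5S,6Z,8R)-5,8,9-tris(tert-butyldimethylsilyloxy)-3,7-dimethylnona-2,6-dien-1-ol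
Conditions: i-Bu2AlH (2.2 equiv), CH2Cl2, −78 °C; Rochelle salt work-up
Reagents that add atoms: none
Why: 1,2-Reduction of the enoate to the allylic alcohol; silyl ethers and alkene geometry are not affected.

Step 12
Reactants: 15 (2Z,5S,6Z,8R)-5,8,9-tris(tert-butyldimethylsilyloxy)-3,7-dimethylnona-2,6-dien-1-ol
Product: 16 (2Z,5S,6Z,8R)-5,8,9-tris(tert-butyldimethylsilyloxy)-3,7-dimethylnona-2,6-dienal
Conditions: TEMPO (10 mol%), PhI(OAc)2, CH2Cl2, rt
Reagents that add atoms: none
Why: Oxoammonium oxidation of the Z-allylic alcohol as in step 5, chosen because it does not isomerise Z-enals.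

Step 13
Reactants: 16 (2Z,5S,6Z,8R)-5,8,9-tris(tert-butyldimethylsilyloxy)-3,7-dimethylnona-2,6-dienal; 17 tributyl(propa-1,2-dienyl)stannane
Product: 19 (4S,5Z,8S,9Z,11R)-8,11,12-tris(tert-butyldimethylsilyloxy)-6,10-dimethyldodeca-1,2,5,9-tetraen-4-ol, via propargylborane 18 (not isolated)
Conditions: (1S,2S)-N,N'-bis(4-methylbenzenesulfonyl)-1,2-diphenylethane-1,2-diamine, BBr3, CH2Cl2, 0 °C to rt; 17, rt; then 16, −78 °C; pH 7 buffer
Reagents that add atoms: none
Why: Allenylation of an aldehyde by a chiral B-propargyl-1,3,2-diazaborolidine: tin-to-boron SE2' exchange gives 18, which adds through a second SE2' step in a six-membered chair to give the α-allenic carbinol, the C2-symmetric bis-sulfonamide on boron selecting the Si face and setting C6 under reagent control.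

Step 14
Reactants: 19 (4S,5Z,8S,9Z,11R)-8,11,12-tris(tert-butyldimethylsilyloxy)-6,10-dimethyldodeca-1,2,5,9-tetraen-4-ol; 20 (2R)-2-methylbutanoic acid
Product: 21 (4S,5Z,8S,9Z,11R)-8,11,12-tris(tert-butyldimethylsilyloxy)-6,10-dimethyldodeca-1,2,5,9-tetraen-4-yl (2R)-2-methylbutanoate
Conditions: DCC, DMAP (20 mol%), CH2Cl2, 0 °C to rt
Reagents that add atoms: none
Why: Steglich esterification; catalytic DMAP at 0 °C should keep the α-stereocentre of the acid, and C6 is not a reacting centre.

Step 15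
Reactants: 21 (4S,5Z,8S,9Z,11R)-8,11,12-tris(tert-butyldimethylsilyloxy)-6,10-dimethyldodeca-1,2,5,9-tetraen-4-yl (2R)-2-methylbutanoate
Product: 22 (4S,5Z,8S,9Z,11R)-8,11-bis(tert-butyldimethylsilyloxy)-12-hydroxy-6,10-dimethyldodeca-1,2,5,9-tetraen-4-yl (2R)-2-methylbutanoate
Conditions: HF·pyridine, pyridine, THF, 0 °C
Reagents that add atoms: none
Why: Sterically controlled desilylation: buffered HF·pyridine should cleave the primary TBS ether much faster than the two secondary ones and leave ester and allene alone.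

Step 16
Reactants: 22 (4S,5Z,8S,9Z,11R)-8,11-bis(tert-butyldimethylsilyloxy)-12-hydroxy-6,10-dimethyldodeca-1,2,5,9-tetraen-4-yl (2R)-2-methylbutanoate
Product: 23 (4S,5Z,8S,9Z,11R)-8,11-bis(tert-butyldimethylsilyloxy)-6,10-dimethyl-12-oxododeca-1,2,5,9-tetraen-4-yl (2R)-2-methylbutanoate
Conditions: DMP, NaHCO3, CH2Cl2, 0 °C; used at once
Reagents that add atoms: none
Why: Dess–Martin oxidation under bicarbonate buffer forms the aldehyde under neutral conditions, so the α-silyloxy β,γ-unsaturated aldehyde should neither epimerise at C9 nor move its double bond.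

Step 17
Reactants: 23 (4S,5Z,8S,9Z,11R)-8,11-bis(tert-butyldimethylsilyloxy)-6,10-dimethyl-12-oxododeca-1,2,5,9-tetraen-4-yl (2R)-2-methylbutanoate
Product: 24 (2S,6R,7S,8R,9R)-2,9-bis(tert-butyldimethylsilyloxy)-6-[(2R)-2-methylbutanoyloxy]germacra-1(10)Z,4Z,11(13)-trien-12,8-olide
Conditions: Ru3(CO)12 (10 mol%), CO (10 atm), 1,4-dioxane (2 mM), 110 °C
Reagents that add atoms: carbon monoxide, [C-]#[O+]
Why: Proposed new method: zerovalent ruthenium is expected to bind the C8 aldehyde and the inner C7=C11 π-bond of the allene and to couple them oxidatively to an oxaruthenacyclopentane (Ru, O, C8, C7, C11, with C13 as exocyclic methylene), CO then inserts into the Ru–C11 bond and C12–O reductive elimination releases the lactone and the metal; the closest known reaction is the cyclocarbonylation (hetero-Pauson–Khand reaction) of allenyl aldehydes at Ru3(CO)12 or Mo(CO)6, which gives α-methylene-γ-butyrolactones fused to five- and six-membered rings. The ten-membered carbocycle closes in the oxidative coupling by C7–C8 bond formation across an eight-atom tether, a ring size without precedent for this step, and the γ-lactone closes afterwards by acyl–oxygen reductive elimination. C7 (S) follows from the allene face, which the neighbouring C6 centre should control by allylic strain (C6–H in the allene plane, the acyloxy group turned away from the metal), and C8 (R) from the aldehyde face, which C9 and the folding of the chain must control; joining the Si face of C7 to the Re face of C8 gives the trans ring fusion. The step needs the inner and not the terminal allene π-bond (ten- against twelve-membered ring), ring closure and not oligomerisation, and this one face pairing. The two Z-alkenes as turn elements, a possible contact of the C6 ester carbonyl with the metal at the adjacent π-bond, high dilution and CO pressure (which also holds back decarbonylation and ionisation of the allenylic ester) are meant to secure them. None of this is proven, and the 8,9-syn relationship that is needed runs against the open-chain Felkin preference of an α-silyloxy aldehyde.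

Step 18
Reactants: 24 (2S,6R,7S,8R,9R)-2,9-bis(tert-butyldimethylsilyloxy)-6-[(2R)-2-methylbutanoyloxy]germacra-1(10)Z,4Z,11(13)-trien-12,8-olide
Product: 25 (2S,6R,7S,8R,9R)-2,9-dihydroxy-6-[(2R)-2-methylbutanoyloxy]germacra-1(10)Z,4Z,11(13)-trien-12,8-olide (CNP0176600.1)
Conditions: HF·pyridine, pyridine, THF, 0 °C to rt
Reagents that add atoms: none
Why: Fluoride cleavage of both secondary TBS ethers under buffered, weakly acidic conditions that the α-methylene lactone, the ester and the allylic alcohols should tolerate; no stereocentre is affected.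

## Compound list

1 | (4S)-2,2-dimethyl-1,3-dioxolane-4-carbaldehyde, (S)-glyceraldehyde acetonide | O=C[C@@H]1COC(C)(C)O1 | starting material
2 | (4R)-4-(2,2-dibromoethenyl)-2,2-dimethyl-1,3-dioxolane | BrC(Br)=C[C@@H]1COC(C)(C)O1 | intermediate
3 | lithium [(4R)-2,2-dimethyl-1,3-dioxolan-4-yl]acetylide | [Li]C#C[C@@H]1COC(C)(C)O1 | intermediate (not isolated)
4 | methyl 3-[(4R)-2,2-dimethyl-1,3-dioxolan-4-yl]prop-2-ynoate | COC(=O)C#C[C@@H]1COC(C)(C)O1 | intermediate
5 | methyl (2Z)-3-[(4R)-2,2-dimethyl-1,3-dioxolan-4-yl]but-2-enoate | COC(=O)/C=C(/C)[C@@H]1COC(C)(C)O1 | intermediate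
6 | (2Z)-3-[(4R)-2,2-dimethyl-1,3-dioxolan-4-yl]but-2-en-1-ol | OC/C=C(/C)[C@@H]1COC(C)(C)O1 | intermediate
7 | (2Z)-3-[(4R)-2,2-dimethyl-1,3-dioxolan-4-yl]but-2-enal | O=C/C=C(/C)[C@@H]1COC(C)(C)O1 | intermediate
8 | allenylboronic acid pinacol ester, 4,4,5,5-tetramethyl-2-(propa-1,2-dienyl)-1,3,2-dioxaborolane | C=C=CB1OC(C)(C)C(C)(C)O1 | starting material
9 | (4S,5Z)-6-[(4R)-2,2-dimethyl-1,3-dioxolan-4-yl]hept-5-en-1-yn-4-ol | C#CC[C@H](O)/C=C(/C)[C@@H]1COC(C)(C)O1 | intermediate
10 | (2R,3Z,5S)-3-methyloct-3-en-7-yne-1,2,5-triol | C#CC[C@H](O)/C=C(/C)[C@@H](O)CO | intermediate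
11 | (4S,5Z,7R)-4,7,8-tris(tert-butyldimethylsilyloxy)-6-methyloct-5-en-1-yne | C#CC[C@H](O[Si](C)(C)C(C)(C)C)/C=C(/C)[C@@H](O[Si](C)(C)C(C)(C)C)CO[Si](C)(C)C(C)(C)C | intermediate
12 | lithium acetylide of 11 | [Li]C#CC[C@H](O[Si](C)(C)C(C)(C)C)/C=C(/C)[C@@H](O[Si](C)(C)C(C)(C)C)CO[Si](C)(C)C(C)(C)C | intermediate (not isolated)
13 | methyl (5S,6Z,8R)-5,8,9-tris(tert-butyldimethylsilyloxy)-7-methylnon-6-en-2-ynoate | COC(=O)C#CC[C@H](O[Si](C)(C)C(C)(C)C)/C=C(/C)[C@@H](O[Si](C)(C)C(C)(C)C)CO[Si](C)(C)C(C)(C)C | intermediate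
14 | methyl (2Z,5S,6Z,8R)-5,8,9-tris(tert-butyldimethylsilyloxy)-3,7-dimethylnona-2,6-dienoate | COC(=O)/C=C(/C)C[C@H](O[Si](C)(C)C(C)(C)C)/C=C(/C)[C@@H](O[Si](C)(C)C(C)(C)C)CO[Si](C)(C)C(C)(C)C | intermediate
15 | (2Z,5S,6Z,8R)-5,8,9-tris(tert-butyldimethylsilyloxy)-3,7-dimethylnona-2,6-dien-1-ol | OC/C=C(/C)C[C@H](O[Si](C)(C)C(C)(C)C)/C=C(/C)[C@@H](O[Si](C)(C)C(C)(C)C)CO[Si](C)(C)C(C)(C)C | intermediate
16 | (2Z,5S,6Z,8R)-5,8,9-tris(tert-butyldimethylsilyloxy)-3,7-dimethylnona-2,6-dienal | O=C/C=C(/C)C[C@H](O[Si](C)(C)C(C)(C)C)/C=C(/C)[C@@H](O[Si](C)(C)C(C)(C)C)CO[Si](C)(C)C(C)(C)C | intermediate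
17 | tributyl(propa-1,2-dienyl)stannane, allenyltributylstannane | C=C=C[Sn](CCCC)(CCCC)CCCC | starting material
18 | (4S,5S)-1,3-bis(4-methylbenzenesulfonyl)-4,5-diphenyl-2-(prop-2-yn-1-yl)-1,3,2-diazaborolidine | Cc1ccc(cc1)S(=O)(=O)N1B(CC#C)N(S(=O)(=O)c2ccc(C)cc2)[C@@H](c2ccccc2)[C@@H]1c1ccccc1 | intermediate (not isolated)
19 | (4S,5Z,8S,9Z,11R)-8,11,12-tris(tert-butyldimethylsilyloxy)-6,10-dimethyldodeca-1,2,5,9-tetraen-4-ol | C=C=C[C@H](O)/C=C(/C)C[C@H](O[Si](C)(C)C(C)(C)C)/C=C(/C)[C@@H](O[Si](C)(C)C(C)(C)C)CO[Si](C)(C)C(C)(C)C | intermediate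
20 | (2R)-2-methylbutanoic acid | CC[C@@H](C)C(=O)O | starting material
21 | (4S,5Z,8S,9Z,11R)-8,11,12-tris(tert-butyldimethylsilyloxy)-6,10-dimethyldodeca-1,2,5,9-tetraen-4-yl (2R)-2-methylbutanoate | C=C=C[C@H](OC(=O)[C@H](C)CC)/C=C(/C)C[C@H](O[Si](C)(C)C(C)(C)C)/C=C(/C)[C@@H](O[Si](C)(C)C(C)(C)C)CO[Si](C)(C)C(C)(C)C | intermediate
22 | (4S,5Z,8S,9Z,11R)-8,11-bis(tert-butyldimethylsilyloxy)-12-hydroxy-6,10-dimethyldodeca-1,2,5,9-tetraen-4-yl (2R)-2-methylbutanoate | C=C=C[C@H](OC(=O)[C@H](C)CC)/C=C(/C)C[C@H](O[Si](C)(C)C(C)(C)C)/C=C(/C)[C@@H](O[Si](C)(C)C(C)(C)C)CO | intermediate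
23 | (4S,5Z,8S,9Z,11R)-8,11-bis(tert-butyldimethylsilyloxy)-6,10-dimethyl-12-oxododeca-1,2,5,9-tetraen-4-yl (2R)-2-methylbutanoate (key-step precursor) | C=C=C[C@H](OC(=O)[C@H](C)CC)/C=C(/C)C[C@H](O[Si](C)(C)C(C)(C)C)/C=C(/C)[C@@H](O[Si](C)(C)C(C)(C)C)C=O | intermediate
24 | (2S,6R,7S,8R,9R)-2,9-bis(tert-butyldimethylsilyloxy)-6-[(2R)-2-methylbutanoyloxy]germacra-1(10)Z,4Z,11(13)-trien-12,8-olide (key-step product) | C=C1C(=O)O[C@@H]2[C@@H]1[C@H](OC(=O)[C@H](C)CC)/C=C(/C)C[C@H](O[Si](C)(C)C(C)(C)C)/C=C(/C)[C@H]2O[Si](C)(C)C(C)(C)C | intermediate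
25 | (2S,6R,7S,8R,9R)-2,9-dihydroxy-6-[(2R)-2-methylbutanoyloxy]germacra-1(10)Z,4Z,11(13)-trien-12,8-olide, CNP0176600.1 | C=C1C(=O)O[C@@H]2[C@@H]1[C@H](OC(=O)[C@H](C)CC)/C=C(/C)C[C@H](O)/C=C(/C)[C@H]2O | target

## Step count and risks

Total step count: 18. Longest linear sequence: 18 steps (from 1).

Three steps most likely to fail:

1. Step 17 (Proposed new method). Processes that may defeat it are oligomerisation instead of ring closure, coupling at the terminal allene π-bond (twelve-membered ring), the wrong face pairing (cis-lactone or C8 epimer), ionisation of the allenylic ester at the low-valent metal, and decarbonylation or α-epimerisation of the aldehyde at 110 °C. The fallback uses known chemistry: the same C7–C8 bond is closed by the CrCl2-mediated intramolecular allylation of an aldehyde by a 2-(bromomethyl)-2-enoate, the Nozaki–Hiyama–Kishi-type closure established for ten-membered germacranolide rings, and the C8 alkoxide lactonises onto the ester. It sets out from enal 16 and comes back at 24. Zinc alkynylation of 16 with 4-methoxybenzyl propargyl ether should give propargylic alcohol F1; the catalyst is Me2Zn with the ProPhenol ligand 2,6-bis{[2-(hydroxydiphenylmethyl)pyrrolidin-1-yl]methyl}-4-methylphenol, in the enantiomer that directs Si-face attack. Hydroxyl-directed trans-hydroalumination with NaAlH2(OCH2CH2OMe)2 and iodination at −78 °C should give the (Z)-iodoalkene F2, and Steglich acylation with 20 the ester F3. Methoxycarbonylation (PdCl2(PPh3)2, CO, MeOH, Et3N) should give the enoate F4, and 2,3-dichloro-5,6-dicyano-1,4-benzoquinone the allylic alcohol F5. CBr4/PPh3 should give the allylic bromide F6, camphorsulfonic acid in MeOH at 0 °C the primary alcohol F7, and Dess–Martin oxidation the bromo aldehyde F8. CrCl2 in THF/DMF at 2 mM should then close the ring, and the hydroxy ester lactonises to 24.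

2. Step 13. Processes that may defeat it are poor facial selectivity on a β,β-disubstituted Z-enal, Z to E isomerisation of the enal at the Lewis acidic boron, and leakage to the homopropargylic regioisomer. In the fallback the allene is made by hydride delivery instead of allenyl transfer; it sets out from 16 and comes back at 19. The zinc alkynylation described above, run with 2-(prop-2-yn-1-yloxy)tetrahydropyran, should give propargylic alcohol F9. LiAlH4 in Et2O at reflux should then reduce F9 in an SN2' sense (hydride from the aluminium alkoxide to C7, loss of the tetrahydropyranyloxy group from C13) to the allenol 19.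

3. Step 6. Processes that may defeat it are slow addition to the hindered β,β-disubstituted enal, Z to E isomerisation under acid catalysis, and a mismatch with the dioxolane centre. The fallback is carbonyl propargylation from the alcohol oxidation level, which also spares step 5; it sets out from allylic alcohol 6 and comes back at 9. Iridium-catalysed transfer-hydrogenative coupling of 6 with 3-chloro-1-(triisopropylsilyl)prop-1-yne should give the silyl alkyne F10; the catalyst is [Ir(cod)Cl]2 with SEGPHOS (5,5'-bis(diphenylphosphino)-4,4'-bi-1,3-benzodioxole, in the enantiomer that gives 4S), a nitrobenzoic acid co-ligand and Cs2CO3. Bu4NF in THF should then remove the silyl group to give 9.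

## Further compounds

F1 | step 17 | propargylic alcohol: 16 with C6 as CH(OH) carrying C≡C–CH2–O-(4-methoxybenzyl), configuration at C6 as in 19 | COc1ccc(COCC#C[C@H](O)/C=C(/C)C[C@H](O[Si](C)(C)C(C)(C)C)/C=C(/C)[C@@H](O[Si](C)(C)C(C)(C)C)CO[Si](C)(C)C(C)(C)C)cc1
F2 | step 17 | (Z)-iodoalkene: F1 with C7H=C11(I), iodine cis to C6 | COc1ccc(COC/C(I)=C/[C@H](O)/C=C(/C)C[C@H](O[Si](C)(C)C(C)(C)C)/C=C(/C)[C@@H](O[Si](C)(C)C(C)(C)C)CO[Si](C)(C)C(C)(C)C)cc1
F3 | step 17 | (2R)-2-methylbutanoate of F2 | COc1ccc(COC/C(I)=C/[C@H](OC(=O)[C@H](C)CC)/C=C(/C)C[C@H](O[Si](C)(C)C(C)(C)C)/C=C(/C)[C@@H](O[Si](C)(C)C(C)(C)C)CO[Si](C)(C)C(C)(C)C)cc1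
F4 | step 17 | methyl enoate: F3 with CO2Me in place of iodine | COc1ccc(COC/C(C(=O)OC)=C/[C@H](OC(=O)[C@H](C)CC)/C=C(/C)C[C@H](O[Si](C)(C)C(C)(C)C)/C=C(/C)[C@@H](O[Si](C)(C)C(C)(C)C)CO[Si](C)(C)C(C)(C)C)cc1
F5 | step 17 | allylic alcohol: F4 without the 4-methoxybenzyl group | OC/C(C(=O)OC)=C/[C@H](OC(=O)[C@H](C)CC)/C=C(/C)C[C@H](O[Si](C)(C)C(C)(C)C)/C=C(/C)[C@@H](O[Si](C)(C)C(C)(C)C)CO[Si](C)(C)C(C)(C)C
F6 | step 17 | allylic bromide: F5 with C13–Br | BrC/C(C(=O)OC)=C/[C@H](OC(=O)[C@H](C)CC)/C=C(/C)C[C@H](O[Si](C)(C)C(C)(C)C)/C=C(/C)[C@@H](O[Si](C)(C)C(C)(C)C)CO[Si](C)(C)C(C)(C)C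
F7 | step 17 | primary alcohol: F6 with C8–OH | BrC/C(C(=O)OC)=C/[C@H](OC(=O)[C@H](C)CC)/C=C(/C)C[C@H](O[Si](C)(C)C(C)(C)C)/C=C(/C)[C@@H](O[Si](C)(C)C(C)(C)C)CO
F8 | step 17 | bromo aldehyde: F7 with C8 as CHO | BrC/C(C(=O)OC)=C/[C@H](OC(=O)[C@H](C)CC)/C=C(/C)C[C@H](O[Si](C)(C)C(C)(C)C)/C=C(/C)[C@@H](O[Si](C)(C)C(C)(C)C)C=O
F9 | step 13 | propargylic alcohol: 16 with C6 as CH(OH) carrying C≡C–CH2–O-(tetrahydropyran-2-yl), acetal centre unassigned | C1CCC(OC1)OCC#C[C@H](O)/C=C(/C)C[C@H](O[Si](C)(C)C(C)(C)C)/C=C(/C)[C@@H](O[Si](C)(C)C(C)(C)C)CO[Si](C)(C)C(C)(C)C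
F10 | step 6 | (4S,5Z)-6-[(4R)-2,2-dimethyl-1,3-dioxolan-4-yl]-1-(triisopropylsilyl)hept-5-en-1-yn-4-ol | CC(C)[Si](C#CC[C@H](O)/C=C(/C)[C@@H]1COC(C)(C)O1)(C(C)C)C(C)C
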